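## Retrosynthetic overview

- The C13=C14–C15(=O) enone comes from a ruthenium-catalysed redox isomerisation of a 13-yne-15-ol, so C15 never needs stereocontrol.
- The (5Z)-alkene comes from a Wittig reaction of a bicyclic lactol with a C1–C5 carboxylate ylide.
- C12–C13 and C7–C8 are made together in one copper-catalysed, light-driven radical cyclisation/alkynylation of an iodoacetal with a C13–C20 propargylic silyl ether; this is the fragment union.
- The C9/C11 carbinols come from a desymmetrising monosilylation of a meso cyclopentenediol.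
- Rings: the cyclopentane is bought; the only ring formed is the temporary tetrahydrofuran (acetal, then lactol) ring, closed in the cascade and opened in the Wittig step.

Assumption: atom labels C1–C20 follow prostanoid numbering (C1 carboxyl, ring C8–C12); intermediates carrying the carbinol that becomes the C15 ketone, or an acetal/lactol carbon, are used as epimer mixtures at those centres only.

## Route

Step 1
Reactants: 1 cis-cyclopent-4-ene-1,3-diol (meso)
Product: 2 (1S,4R)-4-[(tert-butyldimethylsilyl)oxy]cyclopent-2-en-1-ol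
Conditions: TBSCl (2 equiv), iPr2NEt (1.25 equiv), chiral tert-leucine-derived amino-amide bearing an N-methylimidazol-2-ylmethyl group (20 mol%; the enantiomer that silylates the (R)-carbinol, confirmed by optical rotation against the known compound), THF, −40 °C, 48 h
Reagents that add atoms: tert-butyldimethylsilyl chloride, CC(C)(C)[Si](C)(C)Cl
Why: Catalytic enantioselective silylation of a meso diol, in which the hydrogen-bonded catalyst–diol complex delivers the imidazole-activated silyl chloride to one enantiotopic hydroxyl, so C11 (R, silylated) and C9 (S, free) are set together.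

Step 2
Reactants: 2 (1S,4R)-4-[(tert-butyldimethylsilyl)oxy]cyclopent-2-en-1-ol; 3 ethyl vinyl ether
Product: 4 tert-butyl{[(1R,4S)-4-(1-ethoxy-2-iodoethoxy)cyclopent-2-en-1-yl]oxy}dimethylsilane (both acetal epimers)
Conditions: NIS (1.2 equiv), 3 (3 equiv), CH2Cl2, −30 °C to 0 °C
Reagents that add atoms: N-iodosuccinimide, O=C1CCC(=O)N1I
Why: Iodoacetalisation (Ueno–Stork precursor synthesis), in which the electron-rich enol ether is iodinated far faster than the ring alkene and the free C9 hydroxyl traps the oxocarbenium ion; the acetal carbon is lost later, so its configuration is irrelevant.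

Step 3
Reactants: 5 hexanal; 6 ethynylmagnesium bromide
Product: 7 rac-oct-1-yn-3-ol
Conditions: THF, 0 °C, 1 h; then 1 M HCl
Reagents that add atoms: none
Why: Grignard 1,2-addition of an acetylide to an aldehyde; the racemic carbinol is intended because this carbon ends as the C15 ketone.

Step 4
Reactants: 7 rac-oct-1-yn-3-ol
Product: 8 rac-tert-butyldimethyl(oct-1-yn-3-yloxy)silane
Conditions: TBSCl, imidazole, DMF, rt
Reagents that add atoms: tert-butyldimethylsilyl chloride, CC(C)(C)[Si](C)(C)Cl
Why: Standard silylation, which leaves the alkyne C–H as the only acidic site for the copper/carbonate system of step 5 and matches the core protecting group so that one acid step removes both.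

Step 5
Reactants: 4 tert-butyl{[(1R,4S)-4-(1-ethoxy-2-iodoethoxy)cyclopent-2-en-1-yl]oxy}dimethylsilane; 8 rac-tert-butyldimethyl(oct-1-yn-3-yloxy)silane
Product: 9 (3aR,4S,5R,6aS)-5-[(tert-butyldimethylsilyl)oxy]-4-{3-[(tert-butyldimethylsilyl)oxy]oct-1-yn-1-yl}-2-ethoxyhexahydro-2H-cyclopenta[b]furan (epimers at C2 and at the side-chain carbinol)
Conditions: CuCl (10 mol%), 4,4′,4″-tri-tert-butyl-2,2′:6′,2″-terpyridine (12 mol%), K2CO3 (2 equiv), 8 (1.5 equiv), MeCN (0.03 M), 450 nm LEDs, 25 °C, 24 h
Reagents that add atoms: none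
Why: Proposed new method: a copper-catalysed, visible-light-driven radical cyclisation/alkynylation cascade in which the photoexcited terpyridine-ligated monovalent copper acetylide of 8 reduces the C–I bond of 4, the primary C7 radical closes 5-exo onto C8 (only the cis-fused ring can form, which fixes C8), and the secondary C12 radical, shielded below by the new ring and the C11 silyl ether, is captured from above by the divalent copper acetylide and reductively eliminated from trivalent copper, placing the alkynyl group trans to both neighbours (C12 set); the closest known reaction types are the photoinduced copper-catalysed coupling of unactivated alkyl iodides with terminal alkynes and the tin-mediated Ueno–Stork haloacetal cyclisation/trapping, which have not been merged on a cyclic allylic haloacetal.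

Step 6
Reactants: 9 (3aR,4S,5R,6aS)-5-[(tert-butyldimethylsilyl)oxy]-4-{3-[(tert-butyldimethylsilyl)oxy]oct-1-yn-1-yl}-2-ethoxyhexahydro-2H-cyclopenta[b]furan
Product: 10 (3aR,4S,5R,6aS)-4-(3-hydroxyoct-1-yn-1-yl)hexahydro-2H-cyclopenta[b]furan-2,5-diol (lactol anomers, side-chain carbinol epimers)
Conditions: 2% aq. HCl/THF (3:2), rt, 16 h
Reagents that add atoms: water, O
Why: Acid-catalysed hydrolysis of the mixed acetal to the lactol with concurrent cleavage of both secondary silyl ethers; the alkyne, the propargylic alcohol and the ring stereocentres are inert to dilute acid at room temperature.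

Step 7
Reactants: 11 5-bromopentanoic acid
Product: 12 (4-carboxybutyl)triphenylphosphonium bromide
Conditions: PPh3, MeCN, reflux, 48 h
Reagents that add atoms: triphenylphosphine, c1ccc(cc1)P(c1ccccc1)c1ccccc1
Why: SN2 quaternisation of a primary bromide by the phosphine gives the crystalline Wittig salt.

Step 8
Reactants: 10 (3aR,4S,5R,6aS)-4-(3-hydroxyoct-1-yn-1-yl)hexahydro-2H-cyclopenta[b]furan-2,5-diol; 12 (4-carboxybutyl)triphenylphosphonium bromide
Product: 14 (5Z)-7-[(1R,2S,3R,5S)-3,5-dihydroxy-2-(3-hydroxyoct-1-yn-1-yl)cyclopentyl]hept-5-enoic acid (C15 epimer mixture), via carboxylate ylide 13 (not isolated)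
Conditions: 12 (6 equiv), KOtBu (12 equiv), THF, 0 °C, 40 min; then 10, 0 °C to rt, 2 h; then H2O, 1 M HCl to pH 4
Reagents that add atoms: none
Why: Wittig olefination, in which the lactol opens under base to the hydroxy aldehyde and the unstabilised ylide gives the (5Z)-alkene under kinetic control; the excess ylide covers the three hydroxyls, and the internal alkyne is a spectator.

Step 9
Reactants: 14 (5Z)-7-[(1R,2S,3R,5S)-3,5-dihydroxy-2-(3-hydroxyoct-1-yn-1-yl)cyclopentyl]hept-5-enoic acid
Product: 15 (5Z)-7-{(1R,2R,3R,5S)-3,5-dihydroxy-2-[(1E)-3-oxooct-1-en-1-yl]cyclopentyl}hept-5-enoic acid (15-keto-PGF2α)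
Conditions: RuCl(η5-C9H7)(PPh3)2 (5 mol%), In(OTf)3 (5 mol%), camphorsulfonic acid (10 mol%), THF, 65 °C, 3 h
Reagents that add atoms: none
Why: Ruthenium-catalysed redox isomerisation of a propargylic alcohol, in which the carbinol hydride shifts to the alkyne and protonation of the vinyl-ruthenium species gives the (13E)-enone; both C15 epimers converge, and the non-propargylic C9/C11 carbinols and the (5Z)-alkene are not activated.

## Compound list

1 | cis-cyclopent-4-ene-1,3-diol (meso, 1R,3S) | C1=C[C@@H](O)C[C@H]1O | starting material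
2 | (1S,4R)-4-[(tert-butyldimethylsilyl)oxy]cyclopent-2-en-1-ol | C1=C[C@@H](O)C[C@H]1O[Si](C)(C)C(C)(C)C | intermediate
3 | ethyl vinyl ether | C=COCC | starting material
4 | tert-butyl{[(1R,4S)-4-(1-ethoxy-2-iodoethoxy)cyclopent-2-en-1-yl]oxy}dimethylsilane (acetal epimers) | C1=C[C@@H](OC(CI)OCC)C[C@H]1O[Si](C)(C)C(C)(C)C | intermediate
5 | hexanal | CCCCCC=O | starting material
6 | ethynylmagnesium bromide | C#C[Mg]Br | starting material
7 | rac-oct-1-yn-3-ol | CCCCCC(O)C#C | intermediate
8 | rac-tert-butyldimethyl(oct-1-yn-3-yloxy)silane | CCCCCC(O[Si](C)(C)C(C)(C)C)C#C | intermediate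
9 | (3aR,4S,5R,6aS)-5-[(tert-butyldimethylsilyl)oxy]-4-{3-[(tert-butyldimethylsilyl)oxy]oct-1-yn-1-yl}-2-ethoxyhexahydro-2H-cyclopenta[b]furan (epimers at C2 and side-chain carbinol) | CCCCCC(O[Si](C)(C)C(C)(C)C)C#C[C@@H]1[C@@H](CC2OCC)[C@@H](O2)C[C@H]1O[Si](C)(C)C(C)(C)C | intermediate
10 | (3aR,4S,5R,6aS)-4-(3-hydroxyoct-1-yn-1-yl)hexahydro-2H-cyclopenta[b]furan-2,5-diol (anomers, side-chain carbinol epimers) | CCCCCC(O)C#C[C@@H]1[C@@H](CC2O)[C@@H](O2)C[C@H]1O | intermediate
11 | 5-bromopentanoic acid | OC(=O)CCCCBr | starting material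
12 | (4-carboxybutyl)triphenylphosphonium bromide | OC(=O)CCCC[P+](c1ccccc1)(c1ccccc1)c1ccccc1.[Br-] | intermediate
13 | potassium 5-(triphenyl-λ5-phosphanylidene)pentanoate (ylide, not isolated) | [K+].[O-]C(=O)CCCC=P(c1ccccc1)(c1ccccc1)c1ccccc1 | intermediate
14 | (5Z)-7-[(1R,2S,3R,5S)-3,5-dihydroxy-2-(3-hydroxyoct-1-yn-1-yl)cyclopentyl]hept-5-enoic acid (C15 epimers) | CCCCCC(O)C#C[C@@H]1[C@@H](C/C=C\CCCC(=O)O)[C@@H](O)C[C@H]1O | intermediate
15 | (5Z)-7-{(1R,2R,3R,5S)-3,5-dihydroxy-2-[(1E)-3-oxooct-1-en-1-yl]cyclopentyl}hept-5-enoic acid (15-keto-PGF2α) | CCCCCC(=O)/C=C/[C@@H]1[C@@H](C/C=C\CCCC(=O)O)[C@@H](O)C[C@H]1O | target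

## Step count and risks

Total step count: 9. Longest linear sequence: 6 (steps 1, 2, 5, 6, 8, 9; the branch 3, 4, 5, 6, 8, 9 is equally long; the phosphonium branch 7, 8, 9 is 3).

Steps most likely to fail:

Step 5 (the proposed new cascade). The risks are alkynylation of the C7 radical before ring closure, simple reduction, and diyne formation from 8; high dilution and low copper loading favour the cyclisation. Fallback with known chemistry, setting out from 4 and 8: lithiation of 8 (nBuLi, Et2O, −78 °C) and quenching with Tf2O gives the alkynyl triflone tert-butyldimethyl({1-[(trifluoromethyl)sulfonyl]oct-1-yn-3-yl}oxy)silane F3. Iodoacetal 4 and F3 are then irradiated with a sunlamp in benzene with catalytic (Bu3Sn)2. This is a metal-free radical chain: Ueno–Stork cyclisation, addition of the C12 radical to the triflone, loss of the sulfonyl radical, and iodine abstraction by the trifluoromethyl radical. It returns to the route at 9.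

Step 1 (enantioselective monosilylation). The precedent for this exact diol is from memory and should be checked; the risks are insufficient enantiomeric excess or bis-silylation. Fallback, setting out from 1: lipase-catalysed acetylation (pancreatin, vinyl acetate, Et3N, THF) gives (1S,4R)-4-hydroxycyclopent-2-en-1-yl acetate F1, with the acetate on the carbinol that must end free. Silylation of the remaining hydroxyl (TBSCl, imidazole, DMF) gives (1S,4R)-4-[(tert-butyldimethylsilyl)oxy]cyclopent-2-en-1-yl acetate F2. Methanolysis of the acetate (K2CO3, MeOH) returns to the route at 2.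

Step 9 (redox isomerisation on the unprotected trihydroxy acid). The risks are catalyst inhibition by the carboxylic acid and the 1,3-diol, or incomplete conversion. Fallback, setting out from 14: ruthenium-catalysed trans-hydrosilylation (BnMe2SiH, [(C5Me5)Ru(MeCN)3]PF6, CH2Cl2, 0 °C to rt) gives the vinylsilane (5Z,13Z)-13-(benzyldimethylsilyl)-9α,11α,15(RS)-trihydroxyprosta-5,13-dienoic acid F4. Protodesilylation (TBAF, CuI, THF) gives (5Z,13E)-9α,11α,15(RS)-trihydroxyprosta-5,13-dienoic acid F5 (PGF2α and its 15-epimer). DDQ in dioxane at rt then oxidises only the allylic C15 carbinol and returns to the route at 15.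

Further compounds

F1 | step 1 | (1S,4R)-4-hydroxycyclopent-2-en-1-yl acetate | C1=C[C@@H](OC(C)=O)C[C@H]1O
F2 | step 1 | (1S,4R)-4-[(tert-butyldimethylsilyl)oxy]cyclopent-2-en-1-yl acetate | C1=C[C@@H](OC(C)=O)C[C@H]1O[Si](C)(C)C(C)(C)C
F3 | step 5 | rac-tert-butyldimethyl({1-[(trifluoromethyl)sulfonyl]oct-1-yn-3-yl}oxy)silane | CCCCCC(O[Si](C)(C)C(C)(C)C)C#CS(=O)(=O)C(F)(F)F
F4 | step 9 | (5Z,13Z)-13-(benzyldimethylsilyl)-9α,11α,15(RS)-trihydroxyprosta-5,13-dienoic acid | CCCCCC(O)/C=C(\[Si](C)(C)Cc1ccccc1)[C@@H]1[C@@H](C/C=C\CCCC(=O)O)[C@@H](O)C[C@H]1O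
F5 | step 9 | (5Z,13E)-9α,11α,15(RS)-trihydroxyprosta-5,13-dienoic acid | CCCCCC(O)/C=C/[C@@H]1[C@@H](C/C=C\CCCC(=O)O)[C@@H](O)C[C@H]1O
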